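**Plan**

- Retrosynthetic cuts: the C2–C1' bond between ring C and ring B (aryl boronic acid plus a 7-silyloxy-8-prenylchromone); the C3'–CH2 bond of the side chain (aryl Grignard reagent plus methyl (R)-glycidate, the ester later becoming the isopropenyl group); and, in the pyran ring on ring B, the C4'–O bond, the C5'–C bond and the O–CMe2 bond (aryne plus 3-methylbut-2-enal).
- Enabling feature: ring B carries three neighbouring substituents (carbon at C3', oxygen at C4', carbon at C5'), and the dimethylpyran ring is simply the C4' oxygen and the C5' carbon tied together by the five carbons of an enal. A silyl group on C3' steers the aryne addition and afterwards becomes the attachment point of the side chain; a chlorine on C1' is kept for the bond to ring C.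
- Forward order: ring B as a symmetric bis-silyl aryl triflate, the pyran ring in one operation, the side chain at C3', boron at C1'. The chromone (rings A and C) is made separately from 2,4-dihydroxyacetophenone by Claisen prenylation and enaminone cyclisation. The halves are joined by conjugate addition and both silyl ethers are removed last.
- Stereochemistry: the R carbinol centre comes from methyl (R)-glycidate and its C–O bond is never broken; the 2S centre of the flavanone is set by the chiral bisphosphine on rhodium in the aryl conjugate addition.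

Key step: step 4

Assumption: the (S)-configured bisphosphine is taken to deliver the aryl group to the face of chromone C2 that gives the 2S flavanone, as (S)-biaryl bisphosphines do with cyclic enones; should the sense be the opposite, the (R)-ligand is used.

**Route**

Step 1
Reactants: 1 2,6-dibromo-4-chlorophenol
Product: 2 (2,6-dibromo-4-chlorophenoxy)trimethylsilane
Conditions: (Me3Si)2NH, THF, reflux; volatiles removed
Reagents that add atoms: hexamethyldisilazane, C[Si](C)(C)N[Si](C)(C)C
Why: O-silylation of an acidic phenol with a disilazane, driven by loss of NH3, is routine and should give the silyl ether that the later retro-Brook shift needs.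

Step 2
Reactants: 2 (2,6-dibromo-4-chlorophenoxy)trimethylsilane
Product: 5 [2-bromo-4-chloro-6-(trimethylsilyl)phenoxy]trimethylsilane, via aryllithium 3 (not isolated), via lithium phenoxide 4 (not isolated)
Conditions: n-BuLi (1.05 equiv), THF, −78 °C to rt; then Me3SiCl, 0 °C
Reagents that add atoms: chlorotrimethylsilane, C[Si](C)(C)Cl
Why: Bromine–lithium exchange next to the silyloxy group gives 3, whose silyl group should move from oxygen to carbon (retro-Brook rearrangement) to give 4, and Me3SiCl then caps the phenoxide again; the C–Cl bond does not exchange with n-BuLi at −78 °C.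

Step 3
Reactants: 5 [2-bromo-4-chloro-6-(trimethylsilyl)phenoxy]trimethylsilane
Product: 8 4-chloro-2,6-bis(trimethylsilyl)phenyl trifluoromethanesulfonate, via bis-silyl aryllithium 6 (not isolated), via bis-silyl phenoxide 7 (not isolated)
Conditions: n-BuLi (1.05 equiv), THF, −78 °C to rt; then Tf2O, −78 °C to rt
Reagents that add atoms: trifluoromethanesulfonic anhydride, O=S(=O)(OS(=O)(=O)C(F)(F)F)C(F)(F)F
Why: A second bromine–lithium exchange and retro-Brook shift should place the second silyl group on carbon, and O-sulfonylation of phenoxide 7 with Tf2O then gives the symmetric aryne precursor.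

Step 4
Reactants: 8 4-chloro-2,6-bis(trimethylsilyl)phenyl trifluoromethanesulfonate; 9 3-methylbut-2-enal
Product: 13 6-chloro-2,2-dimethyl-8-(trimethylsilyl)-2H-chromene, via 3-silylaryne 10 (not isolated), via benzoxete 11 (not isolated), via ortho-quinone methide 12 (not isolated)
Conditions: CsF (3 equiv), 9 (3 equiv), MeCN, rt
Reagents that add atoms: none
Why: Fluoride can strike either of the two identical silyl groups of 8 and loss of triflate then leads to one and the same aryne 10; the carbonyl oxygen of 9 adds to the aryne carbon beside silicon, the aryl anion closes on the carbonyl carbon (formal [2+2] to benzoxete 11), the four-membered ring opens to the ortho-quinone methide 12, and a thermal oxa-6π electrocyclisation joins oxygen to the dimethyl-bearing carbon. The closest known reaction type is the fluoride-triggered annulation of arynes with α,β-unsaturated aldehydes to 2H-chromenes, and the steering by an ortho silyl group is carried over from additions of small heteroatom nucleophiles to 3-silylarynes. Only the pyran ring is closed for good, by disrotatory 6π electrocyclisation of the cis-dienone unit of 12; the oxete ring is a passing intermediate. No stereocentre remains in 13, because the CH centre of 11 becomes sp2 when the oxete opens. The step needs regioselectivity (oxygen beside silicon, carbon away from it): the electropositive silyl group flattens the neighbouring aryne carbon and makes it the more electrophilic one for a small oxygen nucleophile, and the chlorine para to that carbon pulls in the same direction by placing the developing aryl anion meta to itself. It also needs the second C–Si bond to survive, which should hold because fluoride in MeCN at rt cleaves an aryl silane readily only when a leaving group sits ortho to it.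

Step 5
Reactants: 13 6-chloro-2,2-dimethyl-8-(trimethylsilyl)-2H-chromene
Product: 14 6-chloro-8-iodo-2,2-dimethyl-2H-chromene
Conditions: ICl (1.05 equiv), CH2Cl2, −78 °C; aq Na2S2O3 quench
Reagents that add atoms: iodine monochloride, ClI
Why: Electrophilic ipso-iododesilylation: the silicon-bearing carbon lies ortho to the ring oxygen and the arenium ion is stabilised by the β-silicon effect, so one equivalent of ICl at −78 °C should swap silicon for iodine faster than it adds to the chlorine-deactivated alkene, whose C3 is shielded by the neighbouring quaternary carbon.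

Step 6
Reactants: 14 6-chloro-8-iodo-2,2-dimethyl-2H-chromene; 15 methyl (R)-glycidate
Product: 17 methyl (2R)-3-(6-chloro-2,2-dimethyl-2H-chromen-8-yl)-2-hydroxypropanoate, via arylmagnesium chloride 16 (not isolated)
Conditions: i-PrMgCl·LiCl (1.05 equiv), THF, −20 to 0 °C; then CuI (10 mol %), 15 (1.2 equiv), −40 to −20 °C; aq NH4Cl
Reagents that add atoms: none
Why: Iodine–magnesium exchange takes the C–I bond and leaves C–Cl, and the CuI-catalysed SN2 opening of the glycidic ester by the aryl Grignard reagent should occur at the unsubstituted CH2 terminus at low temperature, so the R centre of 15 passes into 17 without any bond to it being broken.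

Step 7
Reactants: 17 methyl (2R)-3-(6-chloro-2,2-dimethyl-2H-chromen-8-yl)-2-hydroxypropanoate
Product: 18 methyl (2R)-2-[(tert-butyldimethylsilyl)oxy]-3-(6-chloro-2,2-dimethyl-2H-chromen-8-yl)propanoate
Conditions: TBSCl, imidazole, DMF, rt
Reagents that add atoms: tert-butyldimethylsilyl chloride, CC(C)(C)[Si](C)(C)Cl
Why: Silyl ether formation protects the secondary alcohol through the Grignard, ylide, palladium and rhodium steps.

Step 8
Reactants: 18 methyl (2R)-2-[(tert-butyldimethylsilyl)oxy]-3-(6-chloro-2,2-dimethyl-2H-chromen-8-yl)propanoate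
Product: 19 (2R)-2-[(tert-butyldimethylsilyl)oxy]-3-(6-chloro-2,2-dimethyl-2H-chromen-8-yl)-N-methoxy-N-methylpropanamide
Conditions: MeNH(OMe)·HCl (1.5 equiv), i-PrMgCl (3.0 equiv), THF, −20 °C
Reagents that add atoms: N,O-dimethylhydroxylamine hydrochloride, CNOC.Cl
Why: Weinreb amide formation: the magnesium amide made from MeNH(OMe)·HCl and i-PrMgCl should displace methoxide from the ester at −20 °C, conditions under which α-silyloxy esters keep their configuration.

Step 9
Reactants: 19 (2R)-2-[(tert-butyldimethylsilyl)oxy]-3-(6-chloro-2,2-dimethyl-2H-chromen-8-yl)-N-methoxy-N-methylpropanamide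
Product: 20 (3R)-3-[(tert-butyldimethylsilyl)oxy]-4-(6-chloro-2,2-dimethyl-2H-chromen-8-yl)butan-2-one
Conditions: MeMgBr (1.5 equiv), THF, −20 to 0 °C; aq NH4Cl
Reagents that add atoms: methylmagnesium bromide, C[Mg]Br
Why: Grignard addition to a Weinreb amide stops at the chelated tetrahedral intermediate, so the methyl ketone should form without over-addition.

Step 10
Reactants: 20 (3R)-3-[(tert-butyldimethylsilyl)oxy]-4-(6-chloro-2,2-dimethyl-2H-chromen-8-yl)butan-2-one
Product: 21 tert-butyl{[(2R)-1-(6-chloro-2,2-dimethyl-2H-chromen-8-yl)-3-methylbut-3-en-2-yl]oxy}dimethylsilane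
Conditions: Ph3PCH3Br, KN(SiMe3)2, THF, 0 °C; then 20, −78 to 0 °C
Reagents that add atoms: methyltriphenylphosphonium bromide, C[P+](c1ccccc1)(c1ccccc1)c1ccccc1.[Br-]
Why: Wittig methylenation: the non-stabilised ylide should add to the methyl ketone faster than it deprotonates it at low temperature, so the α-silyloxy centre keeps its R configuration while the isopropenyl group is formed.

Step 11
Reactants: 21 tert-butyl{[(2R)-1-(6-chloro-2,2-dimethyl-2H-chromen-8-yl)-3-methylbut-3-en-2-yl]oxy}dimethylsilane
Product: 22 tert-butyl{[(2R)-1-[2,2-dimethyl-6-(4,4,5,5-tetramethyl-1,3,2-dioxaborolan-2-yl)-2H-chromen-8-yl]-3-methylbut-3-en-2-yl]oxy}dimethylsilane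
Conditions: B2pin2 (1.5 equiv), Pd2(dba)3 (2 mol %), XPhos (8 mol %), KOAc (3 equiv), 1,4-dioxane, 100 °C
Reagents that add atoms: bis(pinacolato)diboron, CC1(C)OB(OC1(C)C)B1OC(C)(C)C(C)(C)O1
Why: Miyaura borylation: the bulky electron-rich biaryl phosphine XPhos lets zerovalent palladium insert into the electron-rich aryl C–Cl bond, and acetate-assisted transmetalation with B2pin2 should give the aryl boronate without touching the alkenes or the silyl ether.

Step 12
Reactants: 22 tert-butyl{[(2R)-1-[2,2-dimethyl-6-(4,4,5,5-tetramethyl-1,3,2-dioxaborolan-2-yl)-2H-chromen-8-yl]-3-methylbut-3-en-2-yl]oxy}dimethylsilane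
Product: 23 {8-[(2R)-2-[(tert-butyldimethylsilyl)oxy]-3-methylbut-3-en-1-yl]-2,2-dimethyl-2H-chromen-6-yl}boronic acid
Conditions: NaIO4 (3 equiv), NH4OAc (3 equiv), acetone/H2O (1:1), rt
Reagents that add atoms: water, O
Why: Oxidative glycol cleavage: periodate destroys the pinacol released in the hydrolysis equilibrium of the boronate, which should pull the ester over to the free boronic acid needed for transmetalation to rhodium under neutral conditions.

Step 13
Reactants: 24 2,4-dihydroxyacetophenone; 25 3-chloro-3-methylbut-1-yne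
Product: 26 1-{2-hydroxy-4-[(2-methylbut-3-yn-2-yl)oxy]phenyl}ethan-1-one
Conditions: 25 (1.5 equiv), K2CO3, KI, CuI (cat.), acetone, reflux
Reagents that add atoms: none
Why: Copper-assisted O-propargylation (Williamson-type ether synthesis with a tertiary propargylic chloride) should take place at the 4-hydroxyl, because the 2-hydroxyl is tied up in a hydrogen bond to the acetyl group.

Step 14
Reactants: 26 1-{2-hydroxy-4-[(2-methylbut-3-yn-2-yl)oxy]phenyl}ethan-1-one
Product: 27 1-{2-hydroxy-4-[(2-methylbut-3-en-2-yl)oxy]phenyl}ethan-1-one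
Conditions: H2 (1 atm), Pd/CaCO3 poisoned with Pb(OAc)2 (Lindlar catalyst), quinoline, EtOAc, rt
Reagents that add atoms: none
Why: Lindlar semihydrogenation should stop at the alkene, since the poisoned catalyst reduces alkynes much faster than terminal alkenes and leaves the aryl ketone alone.

Step 15
Reactants: 27 1-{2-hydroxy-4-[(2-methylbut-3-en-2-yl)oxy]phenyl}ethan-1-one
Product: 29 1-[2,4-dihydroxy-3-(3-methylbut-2-en-1-yl)phenyl]ethan-1-one, via cyclohexadienone 28 (not isolated)
Conditions: PhNEt2, 130 °C
Reagents that add atoms: none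
Why: Aromatic Claisen rearrangement ([3,3]) of the 1,1-dimethylallyl ether gives dienone 28, which tautomerises to the phenol; migration should go to C3 rather than C5 because the chelated 2-hydroxy ketone fixes the ring double bond between C3 and C4, and the allyl inversion turns the reverse-prenyl ether into a normal prenyl group.

Step 16
Reactants: 29 1-[2,4-dihydroxy-3-(3-methylbut-2-en-1-yl)phenyl]ethan-1-one
Product: 30 1-{2-hydroxy-3-(3-methylbut-2-en-1-yl)-4-[(triisopropylsilyl)oxy]phenyl}ethan-1-one
Conditions: TIPSCl, imidazole, DMF, rt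
Reagents that add atoms: triisopropylsilyl chloride, CC(C)[Si](Cl)(C(C)C)C(C)C
Why: Silyl ether formation should be selective for the 4-hydroxyl, the 2-hydroxyl being hydrogen-bonded to the carbonyl group and flanked on both sides.

Step 17
Reactants: 30 1-{2-hydroxy-3-(3-methylbut-2-en-1-yl)-4-[(triisopropylsilyl)oxy]phenyl}ethan-1-one
Product: 32 8-(3-methylbut-2-en-1-yl)-7-[(triisopropylsilyl)oxy]-4H-chromen-4-one, via enaminone 31 (not isolated)
Conditions: Me2NCH(OMe)2, toluene, 90 °C; then 1 M HCl (aq), CH2Cl2, rt
Reagents that add atoms: N,N-dimethylformamide dimethyl acetal, COC(OC)N(C)C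
Why: Chromone synthesis by the enaminone route: condensation of the acetyl CH3 group with the amide acetal gives 31, and acid then promotes conjugate addition of the phenol and loss of dimethylamine to close the pyranone ring.

Step 18
Reactants: 23 {8-[(2R)-2-[(tert-butyldimethylsilyl)oxy]-3-methylbut-3-en-1-yl]-2,2-dimethyl-2H-chromen-6-yl}boronic acid; 32 8-(3-methylbut-2-en-1-yl)-7-[(triisopropylsilyl)oxy]-4H-chromen-4-one
Product: 33 (2S)-2-{8-[(2R)-2-[(tert-butyldimethylsilyl)oxy]-3-methylbut-3-en-1-yl]-2,2-dimethyl-2H-chromen-6-yl}-8-(3-methylbut-2-en-1-yl)-7-[(triisopropylsilyl)oxy]-2,3-dihydro-4H-chromen-4-one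
Conditions: [Rh(OH)((S)-MeO-F12-BIPHEP)]2 (3 mol % Rh; ligand = (S)-6,6'-dimethoxy-2,2'-bis[bis(3,4,5-trifluorophenyl)phosphino]biphenyl), 32 (1.5 equiv), CH2Cl2/H2O (10:1), 30 °C
Reagents that add atoms: none
Why: Rhodium-catalysed asymmetric conjugate addition (Hayashi–Miyaura reaction): the aryl–rhodium species formed by transmetalation should insert the chromone C2=C3 bond from the face left open by the (S)-bisphosphine, which sets the 2S centre, and hydrolysis of the rhodium enolate under neutral conditions avoids ring opening of the flavanone; the remote R centre of the side chain plays no part.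

Step 19
Reactants: 33 (2S)-2-{8-[(2R)-2-[(tert-butyldimethylsilyl)oxy]-3-methylbut-3-en-1-yl]-2,2-dimethyl-2H-chromen-6-yl}-8-(3-methylbut-2-en-1-yl)-7-[(triisopropylsilyl)oxy]-2,3-dihydro-4H-chromen-4-one
Product: 34 (2S)-7-hydroxy-2-{8-[(2R)-2-hydroxy-3-methylbut-3-en-1-yl]-2,2-dimethyl-2H-chromen-6-yl}-8-(3-methylbut-2-en-1-yl)-2,3-dihydro-4H-chromen-4-one (CNP0104040.1)
Conditions: Bu4NF/AcOH (1:1, 4 equiv), THF, 0 °C to rt
Reagents that add atoms: none
Why: Fluoride-mediated desilylation should free the phenol and the allylic alcohol together, the acetic acid buffer keeping the medium from opening the flavanone to the chalcone and thus protecting the 2S centre.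

**Compound list**

1 | 2,6-dibromo-4-chlorophenol | Oc1c(Br)cc(Cl)cc1Br | starting material
2 | (2,6-dibromo-4-chlorophenoxy)trimethylsilane | C[Si](C)(C)Oc1c(Br)cc(Cl)cc1Br | intermediate
3 | [3-bromo-5-chloro-2-(trimethylsilyloxy)phenyl]lithium | C[Si](C)(C)Oc1c([Li])cc(Cl)cc1Br | intermediate (not isolated)
4 | lithium 2-bromo-4-chloro-6-(trimethylsilyl)phenoxide | [Li+].[O-]c1c(Br)cc(Cl)cc1[Si](C)(C)C | intermediate (not isolated)
5 | [2-bromo-4-chloro-6-(trimethylsilyl)phenoxy]trimethylsilane | C[Si](C)(C)Oc1c(Br)cc(Cl)cc1[Si](C)(C)C | intermediate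
6 | [5-chloro-3-(trimethylsilyl)-2-(trimethylsilyloxy)phenyl]lithium | C[Si](C)(C)Oc1c([Li])cc(Cl)cc1[Si](C)(C)C | intermediate (not isolated)
7 | lithium 4-chloro-2,6-bis(trimethylsilyl)phenoxide | [Li+].[O-]c1c([Si](C)(C)C)cc(Cl)cc1[Si](C)(C)C | intermediate (not isolated)
8 | 4-chloro-2,6-bis(trimethylsilyl)phenyl trifluoromethanesulfonate | C[Si](C)(C)c1cc(Cl)cc([Si](C)(C)C)c1OS(=O)(=O)C(F)(F)F | intermediate
9 | 3-methylbut-2-enal | CC(C)=CC=O | starting material
10 | 5-chloro-3-(trimethylsilyl)benzyne (5-chloro-1,2-didehydro-3-(trimethylsilyl)benzene) | C[Si](C)(C)C1=CC(Cl)=CC#C1 | intermediate (not isolated)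
11 | 4-chloro-2-(2-methylprop-1-en-1-yl)-6-(trimethylsilyl)-2H-benzo[b]oxete (racemic) | CC(C)=CC1Oc2c1cc(Cl)cc2[Si](C)(C)C | intermediate (not isolated)
12 | (6Z)-4-chloro-6-(3-methylbut-2-en-1-ylidene)-2-(trimethylsilyl)cyclohexa-2,4-dien-1-one | O=C1/C(=C\C=C(C)C)C=C(Cl)C=C1[Si](C)(C)C | intermediate (not isolated)
13 | 6-chloro-2,2-dimethyl-8-(trimethylsilyl)-2H-chromene | CC1(C)C=Cc2cc(Cl)cc([Si](C)(C)C)c2O1 | intermediate
14 | 6-chloro-8-iodo-2,2-dimethyl-2H-chromene | CC1(C)C=Cc2cc(Cl)cc(I)c2O1 | intermediate
15 | methyl (R)-glycidate (methyl (2R)-oxirane-2-carboxylate) | COC(=O)[C@H]1CO1 | starting material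
16 | (6-chloro-2,2-dimethyl-2H-chromen-8-yl)magnesium chloride (LiCl complex) | Cl[Mg]c1cc(Cl)cc2c1OC(C)(C)C=C2 | intermediate (not isolated)
17 | methyl (2R)-3-(6-chloro-2,2-dimethyl-2H-chromen-8-yl)-2-hydroxypropanoate | COC(=O)[C@H](O)Cc1cc(Cl)cc2c1OC(C)(C)C=C2 | intermediate
18 | methyl (2R)-2-[(tert-butyldimethylsilyl)oxy]-3-(6-chloro-2,2-dimethyl-2H-chromen-8-yl)propanoate | COC(=O)[C@H](O[Si](C)(C)C(C)(C)C)Cc1cc(Cl)cc2c1OC(C)(C)C=C2 | intermediate
19 | (2R)-2-[(tert-butyldimethylsilyl)oxy]-3-(6-chloro-2,2-dimethyl-2H-chromen-8-yl)-N-methoxy-N-methylpropanamide | CON(C)C(=O)[C@H](O[Si](C)(C)C(C)(C)C)Cc1cc(Cl)cc2c1OC(C)(C)C=C2 | intermediate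
20 | (3R)-3-[(tert-butyldimethylsilyl)oxy]-4-(6-chloro-2,2-dimethyl-2H-chromen-8-yl)butan-2-one | CC(=O)[C@H](O[Si](C)(C)C(C)(C)C)Cc1cc(Cl)cc2c1OC(C)(C)C=C2 | intermediate
21 | tert-butyl{[(2R)-1-(6-chloro-2,2-dimethyl-2H-chromen-8-yl)-3-methylbut-3-en-2-yl]oxy}dimethylsilane | C=C(C)[C@H](O[Si](C)(C)C(C)(C)C)Cc1cc(Cl)cc2c1OC(C)(C)C=C2 | intermediate
22 | tert-butyl{[(2R)-1-[2,2-dimethyl-6-(4,4,5,5-tetramethyl-1,3,2-dioxaborolan-2-yl)-2H-chromen-8-yl]-3-methylbut-3-en-2-yl]oxy}dimethylsilane | C=C(C)[C@H](O[Si](C)(C)C(C)(C)C)Cc1cc(B3OC(C)(C)C(C)(C)O3)cc2c1OC(C)(C)C=C2 | intermediate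
23 | {8-[(2R)-2-[(tert-butyldimethylsilyl)oxy]-3-methylbut-3-en-1-yl]-2,2-dimethyl-2H-chromen-6-yl}boronic acid | C=C(C)[C@H](O[Si](C)(C)C(C)(C)C)Cc1cc(B(O)O)cc2c1OC(C)(C)C=C2 | intermediate
24 | 2,4-dihydroxyacetophenone | CC(=O)c1ccc(O)cc1O | starting material
25 | 3-chloro-3-methylbut-1-yne | C#CC(C)(C)Cl | starting material
26 | 1-{2-hydroxy-4-[(2-methylbut-3-yn-2-yl)oxy]phenyl}ethan-1-one | CC(=O)c1ccc(OC(C)(C)C#C)cc1O | intermediate
27 | 1-{2-hydroxy-4-[(2-methylbut-3-en-2-yl)oxy]phenyl}ethan-1-one | CC(=O)c1ccc(OC(C)(C)C=C)cc1O | intermediate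
28 | 4-acetyl-3-hydroxy-2-(3-methylbut-2-en-1-yl)cyclohexa-3,5-dien-1-one (racemic) | CC(=O)C1=C(O)C(CC=C(C)C)C(=O)C=C1 | intermediate (not isolated)
29 | 1-[2,4-dihydroxy-3-(3-methylbut-2-en-1-yl)phenyl]ethan-1-one | CC(=O)c1ccc(O)c(CC=C(C)C)c1O | intermediate
30 | 1-{2-hydroxy-3-(3-methylbut-2-en-1-yl)-4-[(triisopropylsilyl)oxy]phenyl}ethan-1-one | CC(=O)c1ccc(O[Si](C(C)C)(C(C)C)C(C)C)c(CC=C(C)C)c1O | intermediate
31 | (2E)-3-(dimethylamino)-1-{2-hydroxy-3-(3-methylbut-2-en-1-yl)-4-[(triisopropylsilyl)oxy]phenyl}prop-2-en-1-one | CN(C)/C=C/C(=O)c1ccc(O[Si](C(C)C)(C(C)C)C(C)C)c(CC=C(C)C)c1O | intermediate (not isolated)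
32 | 8-(3-methylbut-2-en-1-yl)-7-[(triisopropylsilyl)oxy]-4H-chromen-4-one | O=c1ccoc2c1ccc(O[Si](C(C)C)(C(C)C)C(C)C)c2CC=C(C)C | intermediate
33 | (2S)-2-{8-[(2R)-2-[(tert-butyldimethylsilyl)oxy]-3-methylbut-3-en-1-yl]-2,2-dimethyl-2H-chromen-6-yl}-8-(3-methylbut-2-en-1-yl)-7-[(triisopropylsilyl)oxy]-2,3-dihydro-4H-chromen-4-one | C=C(C)[C@H](O[Si](C)(C)C(C)(C)C)Cc1cc([C@@H]2CC(=O)c3ccc(O[Si](C(C)C)(C(C)C)C(C)C)c(CC=C(C)C)c3O2)cc2c1OC(C)(C)C=C2 | intermediate
34 | (2S)-7-hydroxy-2-{8-[(2R)-2-hydroxy-3-methylbut-3-en-1-yl]-2,2-dimethyl-2H-chromen-6-yl}-8-(3-methylbut-2-en-1-yl)-2,3-dihydro-4H-chromen-4-one (CNP0104040.1) | C=C(C)[C@H](O)Cc1cc([C@@H]2CC(=O)c3ccc(O)c(CC=C(C)C)c3O2)cc2c1OC(C)(C)C=C2 | target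

**Step count**

Total: 19 steps. Longest linear sequence: 14 steps (steps 1–12, 18 and 19, from 2,6-dibromo-4-chlorophenol); the chromone branch (steps 13–17) has 5 steps.

**Steps most likely to fail**

1. Step 4. Oxygen may add to the aryne carbon remote from silicon (loss of regiocontrol), the aryne may be diverted into an ene reaction with the allylic methyl groups of 9 or into 2:1 adducts, or fluoride may strip the second silyl group. The fallback is the classical chromene construction without an aryne. It sets out from 1: n-BuLi (2.1 equiv, THF, −78 °C) followed by water removes one bromine and gives 2-bromo-4-chlorophenol F1. Copper-assisted O-alkylation with 25 (K2CO3, KI, CuI, acetone, reflux) gives 2-bromo-4-chloro-1-[(2-methylbut-3-yn-2-yl)oxy]benzene F2. Heating in PhNEt2 at about 190 °C (propargyl Claisen rearrangement, 1,5-hydrogen shift, oxa-6π electrocyclisation) should give 8-bromo-6-chloro-2,2-dimethyl-2H-chromene F3. Bromine–lithium exchange (n-BuLi, THF, −78 °C) gives (6-chloro-2,2-dimethyl-2H-chromen-8-yl)lithium F4, and MgCl2 turns it into the arylmagnesium chloride 16, where the route is rejoined in step 6; steps 1 to 5 are then not needed.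

2. Step 5. Addition of ICl across the electron-rich C3=C4 bond of the chromene may compete with ipso substitution at the silicon-bearing carbon, leaving under- and over-halogenated material. The fallback sacrifices the alkene on purpose and restores it, instead of relying on a rate difference. It sets out from 13: excess ICl (2.2 equiv, CH2Cl2, −78 to 0 °C) iodinates C8 and saturates the alkene, giving racemic trans-4,6-dichloro-3,8-diiodo-2,2-dimethylchromane F5. NaI in acetone at rt then exchanges the benzylic chloride (Finkelstein reaction), and the vicinal diiodide loses I2 to restore the alkene, which should return 14, where the route is rejoined.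

3. Step 18. Aryl transfer to the electron-rich, 8-substituted chromone may be slow so that protodeboronation of 23 takes over, facial control may be incomplete, or the flavanone may open to the chalcone with loss of the C2 configuration. The fallback keeps the two partners but changes the metal and the catalytic cycle. It sets out from 23 and 32: conjugate addition under cationic divalent palladium catalysis, Pd(OCOCF3)2 with (R)-t-BuPyOx [(4R)-4-tert-butyl-2-(pyridin-2-yl)-4,5-dihydrooxazole], NH4PF6, H2O, ClCH2CH2Cl, 60 °C. This needs neither base nor a metal hydroxide and is known for arylboronic acids and chromones; the R ligand is the one expected, by analogy with cyclic enones, to give the 2S product. The product is 33, where the route is rejoined, and no new compound is made (F0).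

**Further compounds**

F1 | step 4 | 2-bromo-4-chlorophenol | Oc1ccc(Cl)cc1Br
F2 | step 4 | 2-bromo-4-chloro-1-[(2-methylbut-3-yn-2-yl)oxy]benzene | C#CC(C)(C)Oc1ccc(Cl)cc1Br
F3 | step 4 | 8-bromo-6-chloro-2,2-dimethyl-2H-chromene | CC1(C)C=Cc2cc(Cl)cc(Br)c2O1
F4 | step 4 | (6-chloro-2,2-dimethyl-2H-chromen-8-yl)lithium | [Li]c1cc(Cl)cc2c1OC(C)(C)C=C2
F5 | step 5 | trans-4,6-dichloro-3,8-diiodo-2,2-dimethylchromane (racemic, one enantiomer drawn) | CC1(C)Oc2c(I)cc(Cl)cc2[C@H](Cl)[C@H]1I
F0 | step 18 | none | none
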